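**Retrosynthetic overview**
1. The last bond made is the C6–O–acyl bond. A chiral copper catalyst veratroylates only one antipode of a racemic syn-1,3-diol, so the ester bond and the absolute configuration come from the same step.
2. Ring B (seven-membered) is opened at C8=C9, by ring-closing metathesis of an allyl/2-methylallyl diene.
3. C6–C7 goes back to a β-hydroxy aldehyde (chelate-controlled 2-methylallyl addition). C1–C10 and C5–H go back to a cyclopentene carbaldehyde (conjugate allylation, kinetic protonation). The C4 carbinol steers all of these.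
4. Ring A (five-membered) is bought as 2-bromo-3-methylcyclopent-2-en-1-one, and the isopropyl group (at C4) and the formyl carbon (C6) are added to it.
5. Ring order: ring A is purchased and ring B is closed in step 5.

**Notes before the steps**
- Atom labels follow daucane numbering: C1 is the quaternary ring-fusion carbon, C4 the carbinol carbon bearing isopropyl, C5 the ring-fusion CH, C6 the ester carbon, and C8=C9 the ring alkene.
- Compounds 3, 5, 6, 9, 10, 12 and 13 are racemic. Name and SMILES show the antipode that ends up in 15.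
- In step 6 Ph-BOX is taken as whichever ligand antipode acylates the wanted antipode of 13; both hands of the ligand are equally available.

**Step 1**
Reactants: 1 2-bromo-3-methylcyclopent-2-en-1-one; 2 isopropylmagnesium chloride
Product: 3 (1R)-2-bromo-3-methyl-1-(propan-2-yl)cyclopent-2-en-1-ol as racemate
Conditions: 2 (1.3 equiv), LaCl3·2LiCl (1.0 equiv), THF, 0 °C; H2O
Reagents that add atoms: isopropylmagnesium chloride, CC(C)[Mg]Cl
Why: This is a lanthanum-salt-promoted Grignard 1,2-addition in which the oxophilic salt activates the carbonyl and holds back enolisation, β-hydride reduction and Br/Mg exchange, the fully substituted β-carbon disfavours 1,4-attack, and the C4 carbinol centre forms racemic and is sorted in step 6.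

**Step 2**
Reactants: 3 (1R)-2-bromo-3-methyl-1-(propan-2-yl)cyclopent-2-en-1-ol; 4 N,N-dimethylformamide
Product: 6 (5R)-5-hydroxy-2-methyl-5-(propan-2-yl)cyclopent-1-ene-1-carbaldehyde as racemate, via dilithio species 5 (not isolated)
Conditions: t-BuLi (3.1 equiv), Et2O, −78 °C; 4 (3 equiv), −78 to 0 °C; H2O
Reagents that add atoms: N,N-dimethylformamide, CN(C)C=O
Why: Bromine–lithium exchange on the lithium alkoxide followed by Bouveault-type formylation of the vinyllithium puts C6 on C5 without touching the C4 centre.

**Step 3**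
Reactants: 6 (5R)-5-hydroxy-2-methyl-5-(propan-2-yl)cyclopent-1-ene-1-carbaldehyde; 7 allylmagnesium bromide; 8 chlorotrimethylsilane
Product: 10 (1S,2S,5R)-5-hydroxy-2-methyl-5-(propan-2-yl)-2-(prop-2-en-1-yl)cyclopentane-1-carbaldehyde as racemate, via silyl enol ether 9 (not isolated)
Conditions: 7 (3 equiv), CuBr·SMe2 (3 equiv), LiCl, 8 (4 equiv), THF, −78 °C; aq NH4Cl/NH3 wash; crude 9: Bu4NF, AcOH, THF, −78 to −20 °C
Reagents that add atoms: allylmagnesium bromide, C=CC[Mg]Br; chlorotrimethylsilane, C[Si](C)(C)Cl (its silyl group sits only in 9 and is gone in 10)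
Why: In this chlorosilane-accelerated 1,4-addition of allylcopper the isopropyl group sits pseudo-axial to avoid the formyl group and blocks one face while the alkoxide binds the metal, so allyl enters C1 cis to oxygen, and the non-acidic fluoride desilylation then protonates C5 kinetically from the same open face (H5 cis to OH) without loss of the β-hydroxyl.

**Step 4**
Reactants: 10 (1S,2S,5R)-5-hydroxy-2-methyl-5-(propan-2-yl)-2-(prop-2-en-1-yl)cyclopentane-1-carbaldehyde; 11 2-methylallylmagnesium chloride
Product: 12 (1R)-1-[(1R,2S,5R)-5-hydroxy-2-methyl-5-(propan-2-yl)-2-(prop-2-en-1-yl)cyclopentyl]-3-methylbut-3-en-1-ol as racemate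
Conditions: 11 (2.5 equiv), THF/CH2Cl2, −78 °C; H2O
Reagents that add atoms: 2-methylallylmagnesium chloride, CC(=C)C[Mg]Cl
Why: In this chelation-controlled Grignard addition (Cram chelate model) the first equivalent makes the magnesium alkoxide, which ties up the aldehyde oxygen in a six-membered chelate whose axial isopropyl group closes one face, so C7 enters from the other face and ends up equatorial with H6 anti to H5 (6R), and the low temperature outruns epimerisation and retro-aldol cleavage.

**Step 5**
Reactants: 12 (1R)-1-[(1R,2S,5R)-5-hydroxy-2-methyl-5-(propan-2-yl)-2-(prop-2-en-1-yl)cyclopentyl]-3-methylbut-3-en-1-ol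
Product: 13 (3R,3aR,4R,8aS)-6,8a-dimethyl-3-(propan-2-yl)-1,2,3,3a,4,5,8,8a-octahydroazulene-3,4-diol as racemate
Conditions: second-generation Grubbs catalyst (H2IMes)(PCy3)Cl2Ru=CHPh (5 mol %), 1,4-benzoquinone (10 mol %), CH2Cl2 (0.005 M), 40 °C
Reagents that add atoms: none
Why: In this ring-closing olefin metathesis the carbene loads on the monosubstituted allyl group and closes onto the 1,1-disubstituted alkene, which places the trisubstituted double bond regiospecifically at C8=C9, and the trans side arms on ring A give the trans-fused 5-7 system with no stereocentre touched.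

**Step 6**
Reactants: 13 (3R,3aR,4R,8aS)-6,8a-dimethyl-3-(propan-2-yl)-1,2,3,3a,4,5,8,8a-octahydroazulene-3,4-diol (racemate); 14 3,4-dimethoxybenzoyl chloride
Product: 15 (3R,3aR,4R,8aS)-3-hydroxy-6,8a-dimethyl-3-(propan-2-yl)-1,2,3,3a,4,5,8,8a-octahydroazulen-4-yl 3,4-dimethoxybenzoate, single enantiomer
Conditions: 14 (0.55 equiv), Cu(OTf)2 (5 mol %), Ph-BOX (5.5 mol %) of the handedness that delivers (3R,3aR,4R,8aS)-15, K2CO3 (1.0 equiv), CH2Cl2, −20 °C, stopped near 50 % conversion; chromatography removes the unreacted mirror-image diol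
Reagents that add atoms: 3,4-dimethoxybenzoyl chloride, COc1ccc(C(=O)Cl)cc1OC
Why: Proposed new method: the syn-1,3-diol binds the divalent copper of the Cu(OTf)2/Ph-BOX complex as a six-membered chelate, which after deprotonation by K2CO3 activates only the less hindered secondary C6 oxygen toward 14, and because the axial isopropyl group and ring B of the two antipodes fall into opposite quadrants of the C2-symmetric ligand only the (3R,3aR,4R,8aS)-chelate is acylated fast, so the ester C–O bond and the absolute configuration are fixed together, the closest known reaction type being the copper–bis(oxazoline)-catalysed asymmetric benzoylation (kinetic resolution, desymmetrisation) of 1,2-diols, which has not been shown for secondary/tertiary 1,3-diols.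

**Compound list**
1 | 2-bromo-3-methylcyclopent-2-en-1-one | CC1=C(Br)C(=O)CC1 | starting material
2 | isopropylmagnesium chloride | CC(C)[Mg]Cl | starting material
3 | (1R)-2-bromo-3-methyl-1-(propan-2-yl)cyclopent-2-en-1-ol (racemic) | BrC1=C(C)CC[C@@]1(O)C(C)C | intermediate
4 | N,N-dimethylformamide | CN(C)C=O | starting material
5 | dilithio species: lithium (1R)-2-lithio-3-methyl-1-(propan-2-yl)cyclopent-2-en-1-olate (racemic, not isolated) | [Li]C1=C(C)CC[C@@]1(O[Li])C(C)C | intermediate
6 | (5R)-5-hydroxy-2-methyl-5-(propan-2-yl)cyclopent-1-ene-1-carbaldehyde (racemic) | O=CC1=C(C)CC[C@@]1(O)C(C)C | intermediate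
7 | allylmagnesium bromide | C=CC[Mg]Br | starting material
8 | chlorotrimethylsilane | C[Si](C)(C)Cl | starting material
9 | silyl enol ether: (1R,3S)-3-methyl-1-(propan-2-yl)-3-(prop-2-en-1-yl)-2-[(trimethylsilyloxy)methylidene]cyclopentan-1-ol (racemic, not isolated, enol ether geometry open) | C[Si](C)(C)OC=C1[C@](C)(CC=C)CC[C@@]1(O)C(C)C | intermediate
10 | (1S,2S,5R)-5-hydroxy-2-methyl-5-(propan-2-yl)-2-(prop-2-en-1-yl)cyclopentane-1-carbaldehyde (racemic) | O=C[C@H]1[C@](C)(CC=C)CC[C@@]1(O)C(C)C | intermediate
11 | 2-methylallylmagnesium chloride | CC(=C)C[Mg]Cl | starting material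
12 | (1R)-1-[(1R,2S,5R)-5-hydroxy-2-methyl-5-(propan-2-yl)-2-(prop-2-en-1-yl)cyclopentyl]-3-methylbut-3-en-1-ol (racemic) | O[C@H](CC(C)=C)[C@H]1[C@](C)(CC=C)CC[C@@]1(O)C(C)C | intermediate
13 | (3R,3aR,4R,8aS)-6,8a-dimethyl-3-(propan-2-yl)-1,2,3,3a,4,5,8,8a-octahydroazulene-3,4-diol (racemic) | O[C@@H]1CC(C)=CC[C@]2(C)CC[C@@](O)(C(C)C)[C@@H]12 | intermediate
14 | 3,4-dimethoxybenzoyl chloride | COc1ccc(C(=O)Cl)cc1OC | starting material
15 | (3R,3aR,4R,8aS)-3-hydroxy-6,8a-dimethyl-3-(propan-2-yl)-1,2,3,3a,4,5,8,8a-octahydroazulen-4-yl 3,4-dimethoxybenzoate | COc1ccc(C(=O)O[C@@H]2CC(C)=CC[C@]3(C)CC[C@@](O)(C(C)C)[C@@H]23)cc1OC | target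

**Total step count:** 6. **Longest linear sequence:** 6.

**Three steps most likely to fail**

Step 6 (the new method). The hindered tertiary hydroxyl may bind copper too weakly, so selectivity between the antipodes could be low. The fallback uses known chemistry, sets out from 13 and comes back at 15. Racemic 13 is esterified at the C6 hydroxyl with (S)-2-methoxy-2-phenylacetic acid (DCC, DMAP, CH2Cl2). This gives two diastereomers: the (S)-2-methoxy-2-phenylacetate of the (3R,3aR,4R,8aS)-diol F3 and the (S)-2-methoxy-2-phenylacetate of the (3S,3aS,4S,8aR)-diol F4. They are separated on silica. LiOH in THF/H2O frees enantiopure 13 from F3, and plain acylation with 14 (Et3N, DMAP, CH2Cl2) gives 15.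

Step 3. Allyl metal species tend to attack aldehydes 1,2, and the β-carbon is fully substituted. The fallback sets out from 6 and comes back at 10. It accepts the 1,2-addition and moves the allyl group by a sigmatropic shift. Reagent 7 (2.2 equiv, THF, −78 °C) gives 1-[(5R)-5-hydroxy-2-methyl-5-(propan-2-yl)cyclopent-1-en-1-yl]but-3-en-1-ol F1 as both carbinol epimers. KH and 18-crown-6 in THF (0 °C to room temperature) then trigger the anionic oxy-Cope rearrangement, which delivers allyl to C1 on the face away from the isopropyl group. Quenching the enolate with AcOH at −78 °C gives 10.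

Step 4. Very reactive allylic Grignard reagents can ignore the chelate and give a poor C6 epimer ratio. The fallback sets out from 10 and comes back at 12. It replaces substrate control by reagent control. B-(2-methylallyl)diisopinocampheylborane made from (−)-α-pinene (Et2O, −78 °C, then NaOH/H2O2) sets C6 as R on both antipodes of 10. The wanted antipode gives 12. The other antipode gives the diastereomer (1R)-1-[(1S,2R,5S)-5-hydroxy-2-methyl-5-(propan-2-yl)-2-(prop-2-en-1-yl)cyclopentyl]-3-methylbut-3-en-1-ol F2, which is removed by chromatography, so 12 is already enriched before step 6.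

**Further compounds**
F1 | step 3 | 1-[(5R)-5-hydroxy-2-methyl-5-(propan-2-yl)cyclopent-1-en-1-yl]but-3-en-1-ol (racemic, both carbinol epimers) | C=CCC(O)C1=C(C)CC[C@@]1(O)C(C)C
F2 | step 4 | (1R)-1-[(1S,2R,5S)-5-hydroxy-2-methyl-5-(propan-2-yl)-2-(prop-2-en-1-yl)cyclopentyl]-3-methylbut-3-en-1-ol | O[C@H](CC(C)=C)[C@@H]1[C@@](C)(CC=C)CC[C@]1(O)C(C)C
F3 | step 6 | (3R,3aR,4R,8aS)-3-hydroxy-6,8a-dimethyl-3-(propan-2-yl)-1,2,3,3a,4,5,8,8a-octahydroazulen-4-yl (S)-2-methoxy-2-phenylacetate | CO[C@H](C(=O)O[C@@H]2CC(C)=CC[C@]3(C)CC[C@@](O)(C(C)C)[C@@H]23)c1ccccc1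
F4 | step 6 | (3S,3aS,4S,8aR)-3-hydroxy-6,8a-dimethyl-3-(propan-2-yl)-1,2,3,3a,4,5,8,8a-octahydroazulen-4-yl (S)-2-methoxy-2-phenylacetate | CO[C@H](C(=O)O[C@H]2CC(C)=CC[C@@]3(C)CC[C@](O)(C(C)C)[C@H]23)c1ccccc1
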